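**Reading time.** I read epsilon, zeta and delta 10 min after the first portion of second substrate, and I want the target then.

| flask | starting material | second substrate | gas | free catalyst | impurity | remark | time |
|---|---|---|---|---|---|---|---|
| dawn | 2.6 mM | 1 equiv (in portions, 3) | 8.6 mM (held) | 20 mol% | 3.7 mM | run made earlier; portions every 3.0 min |  |
| summer | 28 mM | 1 equiv (in portions, 3) | 8.6 mM (held) | 20 mol% | 3.7 mM | run made earlier; portions every 3.0 min |  |
| epsilon | 2.0 mM | 1.00 equiv (in portions, 3) | 8.6 mM (held) | 20 mol% | 3.7 mM | the portions of second substrate follow each other after 3.0 min, the first at the start | 10 min |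
| zeta | 6.0 mM | 1.00 equiv (in portions, 3) | 8.6 mM (held) | 20 mol% | 3.7 mM | the portions of second substrate follow each other after 3.0 min, the first at the start | 10 min |
| delta | 20 mM | 1.00 equiv (in portions, 3) | 8.6 mM (held) | 20 mol% | 3.7 mM | the portions of second substrate follow each other after 3.0 min, the first at the start | 10 min |

- dawn (time / min: target / %, starting material / %): 1.33: 0.5, 101.2; 3.00: 1.0, 100.7; 4.00: 0, 99.5; 6.00: 0.2, 99.4; 8.00: 0.1, 99.6
- summer (time / min: target / %, starting material / %): 0.667: 5.0, 96.3; 2.00: 12.6, 88.7; 3.00: 15.6, 83.2; 5.00: 23.2, 74.9; 8.00: 36.3, 64.7

(scatter of a reading: 1 percentage point)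

- [target] at the end for epsilon, zeta, delta, in this order
- the course of these numbers from the first flask to the last (rises, then falls / hardly changes / falls all the way / rises all the way / falls, then rises)

- at the start none of the gas is in solution
- "hardly changes" means that all values lie within two and a half points (for a concentration: within two and a half percent of the largest)

**Starting material.** This charge is the setting that moves. The catalyst rises with it at 20 mol%, while the impurity stays at 3.7 mM. I take the impurity to destroy catalyst one for one, so I carry the surplus catalyst, the catalyst charged less the impurity charged, 0.300 mM in delta. Dawn's surplus is −3.18 mM, and its target reads 0.1 % at 8.00 min, inside the scatter. Summer's surplus is 1.90 mM, and its target reads 36.3 % at 8.00 min. Epsilon has −3.30 mM and zeta −2.50 mM, both below zero like dawn's, so I expect from each a target inside the scatter.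

**Portions.** By hand, a portion of second substrate should show as a step in the target if it slowed the target. Summer's target gains 1.27 mM/min up to 3.00 min and 1.16 mM/min after it. I read no step there, so I leave the dosing out.

**Time.** With the surplus steady and the gas held, I treat the starting material as falling pseudo-first-order, at a rate constant equal to the surplus times a constant per mM of surplus. Integrated, the share left is the exponential of minus that constant times surplus times time. Summer's reading of 64.7 % left at 8.00 min gives, with the scatter of that reading, 0.0286 /mM/min. For delta at 10 min I therefore reckon 1.65 mM of target.

**The forecast.** It gives 0 mM, 0 mM and 1.9 mM, a row that rises all the way, and calls delta “very sensitive to the small excess”. My delta is lower than its figure.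

**The flask.** The simulation gives 4.13 × 10⁻⁴ mM, 0.00461 mM and 1.83 mM, a row that rises all the way.

    starting material + reagent + free catalyst → free catalyst + target (k = 57.8 /M²/s)
    second substrate + reagent + free catalyst → free catalyst + second product (k = 171 /M²/s)
    gas ⇌ reagent, rate k3*(csat - [reagent]) (kL = 0.485 /s)
    free catalyst + impurity → spent catalyst (k = 139 /M/s)

**The surplus.** In delta at 10.0 min the free catalyst stands at 7.50 % of the catalyst charged, which is 0.300 mM, level with the surplus of 0.300 mM. Zeta's surplus below zero, set against its impurity charge, leaves 67.6 % of that impurity over, and zeta's impurity still unbound at 10.0 min is 68 %.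

(The runs stem from a simulated flask for an exercise; noise was put on by code.)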